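The two-carbon bridge is cut between its CH2 groups. The benzylic CH2 stands para to the phenolic oxygen of ring A (the pentasubstituted salicylaldehyde ring), so it is the exocyclic carbon of a para-quinone methide. Its neighbour is alpha to carbinol C-3, hence the methyl carbon of a styryl methyl ketone. In one flask Me3SiOTf silylates both partners, ionises the benzylic silyl ether to a dearomatised O-silyl quinone methide cation and lets a 2-silyloxydiene attack it. Rearomatisation gives the complete chain with only ring A's phenol free. Ring A is then locally C2-symmetric, so ortho-formylation is unambiguous. Catalytic asymmetric methylation of the enone sets C-3.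

Key step: step 4

Assumption: C-3 of the target is S (OH > styryl > CH2CH2Ar > CH3), which corresponds to methyl delivery to the Re face of the ketone. The ligand antipode in step 5 is chosen for that face, by analogy with alkenyl and aryl alkyl ketones in which the flat sp2 arm takes the place of the large group.

Step 1
Reactants: 1 2,5-dihydroxybenzaldehyde
Product: 2 2,5-bis(tert-butyldimethylsilyloxy)benzaldehyde
Conditions: TBSCl (2.4 equiv), imidazole (5 equiv), DMF, rt
Reagents that add atoms: tert-butyldimethylsilyl chloride, CC(C)(C)[Si](C)(C)Cl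
Why: Imidazole-promoted silyl ether formation caps both hydroquinone oxygens, so this ring stays inert to Lewis acid, organozinc and magnesium phenoxide chemistry and only ring A will later carry a free phenol.

Step 2
Reactants: 2 2,5-bis(tert-butyldimethylsilyloxy)benzaldehyde; 3 1-(triphenyl-λ5-phosphanylidene)propan-2-one
Product: 4 (E)-4-[2,5-bis(tert-butyldimethylsilyloxy)phenyl]but-3-en-2-one
Conditions: toluene, 90 °C
Reagents that add atoms: none
Why: The Wittig olefination with a carbonyl-stabilised ylide runs under neutral conditions that spare the silyl ethers and should give the E-enone, whose methyl group is its only enolisable position.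

Step 3
Reactants: 5 4-hydroxy-2,6-dimethylbenzaldehyde
Product: 6 4-(hydroxymethyl)-3,5-dimethylphenol
Conditions: NaBH4, THF/MeOH, 0 °C; aq NH4Cl
Reagents that add atoms: none
Why: Borohydride reduction of the aryl aldehyde at low temperature with a near-neutral quench should stop at the labile para-hydroxybenzyl alcohol without ionisation or over-reduction.

Step 4
Reactants: 4 (E)-4-[2,5-bis(tert-butyldimethylsilyloxy)phenyl]but-3-en-2-one; 6 4-(hydroxymethyl)-3,5-dimethylphenol
Product: 11 (E)-1-[2,5-bis(tert-butyldimethylsilyloxy)phenyl]-5-(4-hydroxy-2,6-dimethylphenyl)pent-1-en-3-one, via silyloxydiene 7 (not isolated), via bis-silyl ether 8 (not isolated), via O-silyl quinone methide cation 9 (not isolated), via aryl trimethylsilyl ether 10 (not isolated)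
Conditions: 4, i-Pr2NEt (3.1 equiv), Me3SiOTf (1.1 equiv), CH2Cl2, 0 °C; then 6, Me3SiOTf (2.2 equiv), −40 °C to rt; work-up aq citric acid/MeOH
Reagents that add atoms: trimethylsilyl trifluoromethanesulfonate, C[Si](C)(C)OS(=O)(=O)C(F)(F)F (its Me3Si groups and triflate appear only in 7–10)
Why: Me3SiOTf/i-Pr2NEt first turns 4 into silyloxydiene 7 and 6 into bis-silyl ether 8; once the base is used up the small excess of Me3SiOTf silylates the benzylic oxygen of 8, (Me3Si)2O departs under the push of the para silyloxy group and the two flanking methyl groups, and the exocyclic CH2 of the resulting cation 9 is attacked by the terminal CH2 of 7, after which loss of Me3Si+ regenerates the promoter and gives 10. The closest known reaction type is the Lewis-acid-mediated SN1 alkylation of silyl enol ethers with electron-rich benzylic electrophiles (Mukaiyama type, run as a one-pot enol silane formation–alkylation), formally a 1,6-addition to a para-quinone methide driven by rearomatisation of ring A. No ring is closed and no stereocentre is formed, and the E-alkene is only a spectator. Site selectivity on the nucleophile is secured because the methyl group is the only enolisable position of 4, and on the electrophile because only the carbon para to oxygen can ionise. Chemoselectivity against Friedel–Crafts self-condensation rests on the far higher nucleophilicity of an enol silane compared with silyloxyarenes, and double alkylation is blocked because no base is left to re-enolise 10. Mild acidic methanolysis at work-up cleaves only the aryl O–SiMe3 bond, so ring A alone emerges with a free phenol.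

Step 5
Reactants: 11 (E)-1-[2,5-bis(tert-butyldimethylsilyloxy)phenyl]-5-(4-hydroxy-2,6-dimethylphenyl)pent-1-en-3-one
Product: 12 4-[(3S,4E)-5-[2,5-bis(tert-butyldimethylsilyloxy)phenyl]-3-hydroxy-3-methylpent-4-en-1-yl]-3,5-dimethylphenol
Conditions: Me2Zn (4 equiv), Ti(Oi-Pr)4 (1.2 equiv), C2-symmetric bis(hydroxycamphorsulfonamide) of trans-cyclohexane-1,2-diamine (10 mol %, antipode for Re-face delivery), toluene/hexane, rt; aq NH4Cl
Reagents that add atoms: dimethylzinc, C[Zn]C
Why: In this catalytic asymmetric 1,2-addition of a dialkylzinc to a ketone under Ti(IV)/chiral bis(sulfonamide)diol catalysis, a reaction type established for alkenyl alkyl ketones, the chiral titanium complex tells the flat styryl arm from the sp3 arylethyl arm and delivers methyl to the Re face, which sets C-3 as S, while one extra equivalent of Me2Zn is spent on the phenolic O–H and no copper is present to open the 1,4-pathway.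

Step 6
Reactants: 12 4-[(3S,4E)-5-[2,5-bis(tert-butyldimethylsilyloxy)phenyl]-3-hydroxy-3-methylpent-4-en-1-yl]-3,5-dimethylphenol
Product: 14 3-[(3S,4E)-5-[2,5-bis(tert-butyldimethylsilyloxy)phenyl]-3-hydroxy-3-methylpent-4-en-1-yl]-6-hydroxy-2,4-dimethylbenzaldehyde, via salicyl alcohol 13 (not isolated)
Conditions: MgCl2 (3 equiv), Et3N (6 equiv), (CH2O)n (8 equiv), THF, reflux; cold aq NH4Cl/citrate buffer (pH 5–6)
Reagents that add atoms: paraformaldehyde (reacts as formaldehyde), C=O
Why: In the Casnati–Skattebøl ortho-formylation only the free phenol of ring A forms a magnesium phenoxide, which delivers coordinated formaldehyde to the ortho carbon to give 13 and is then oxidised by hydride transfer to a second formaldehyde, and because ring A of 12 has a local mirror plane both ortho positions give the same aldehyde while the basic medium leaves the tertiary allylic alcohol, its configuration and the silyl ethers untouched.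

Step 7
Reactants: 14 3-[(3S,4E)-5-[2,5-bis(tert-butyldimethylsilyloxy)phenyl]-3-hydroxy-3-methylpent-4-en-1-yl]-6-hydroxy-2,4-dimethylbenzaldehyde
Product: 15 3-[(3S,4E)-5-(2,5-dihydroxyphenyl)-3-hydroxy-3-methylpent-4-en-1-yl]-6-hydroxy-2,4-dimethylbenzaldehyde (CNP0159341.1)
Conditions: TBAF (2.4 equiv), AcOH (2.6 equiv), THF, 0 °C, argon
Reagents that add atoms: none
Why: Fluoride-induced cleavage of the two aryl silyl ethers, buffered with acetic acid and run under argon, avoids both the acid that would ionise the electron-rich tertiary allylic alcohol and the basic aerobic conditions that would oxidise the hydroquinone, so C-3 and the E-alkene are retained.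

Compound list
1 | 2,5-dihydroxybenzaldehyde | O=Cc1cc(O)ccc1O | starting material
2 | 2,5-bis(tert-butyldimethylsilyloxy)benzaldehyde | O=Cc1cc(O[Si](C)(C)C(C)(C)C)ccc1O[Si](C)(C)C(C)(C)C | intermediate
3 | 1-(triphenyl-λ5-phosphanylidene)propan-2-one | CC(=O)C=P(c1ccccc1)(c1ccccc1)c1ccccc1 | starting material
4 | (E)-4-[2,5-bis(tert-butyldimethylsilyloxy)phenyl]but-3-en-2-one | CC(=O)/C=C/c1cc(O[Si](C)(C)C(C)(C)C)ccc1O[Si](C)(C)C(C)(C)C | intermediate
5 | 4-hydroxy-2,6-dimethylbenzaldehyde | Cc1cc(O)cc(C)c1C=O | starting material
6 | 4-(hydroxymethyl)-3,5-dimethylphenol | Cc1cc(O)cc(C)c1CO | intermediate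
7 | (E)-4-[2,5-bis(tert-butyldimethylsilyloxy)phenyl]-2-(trimethylsilyloxy)buta-1,3-diene | C=C(O[Si](C)(C)C)/C=C/c1cc(O[Si](C)(C)C(C)(C)C)ccc1O[Si](C)(C)C(C)(C)C | intermediate
8 | [2,6-dimethyl-4-(trimethylsilyloxy)phenyl]methyl trimethylsilyl ether | Cc1cc(O[Si](C)(C)C)cc(C)c1CO[Si](C)(C)C | intermediate
9 | (3,5-dimethyl-4-methylidenecyclohexa-2,5-dien-1-ylidene)(trimethylsilyl)oxonium triflate | C=C1C(C)=CC(=[O+][Si](C)(C)C)C=C1C.[O-]S(=O)(=O)C(F)(F)F | intermediate
10 | (E)-1-[2,5-bis(tert-butyldimethylsilyloxy)phenyl]-5-[2,6-dimethyl-4-(trimethylsilyloxy)phenyl]pent-1-en-3-one | Cc1cc(O[Si](C)(C)C)cc(C)c1CCC(=O)/C=C/c1cc(O[Si](C)(C)C(C)(C)C)ccc1O[Si](C)(C)C(C)(C)C | intermediate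
11 | (E)-1-[2,5-bis(tert-butyldimethylsilyloxy)phenyl]-5-(4-hydroxy-2,6-dimethylphenyl)pent-1-en-3-one | Cc1cc(O)cc(C)c1CCC(=O)/C=C/c1cc(O[Si](C)(C)C(C)(C)C)ccc1O[Si](C)(C)C(C)(C)C | intermediate
12 | 4-[(3S,4E)-5-[2,5-bis(tert-butyldimethylsilyloxy)phenyl]-3-hydroxy-3-methylpent-4-en-1-yl]-3,5-dimethylphenol | Cc1cc(O)cc(C)c1CC[C@](C)(O)/C=C/c1cc(O[Si](C)(C)C(C)(C)C)ccc1O[Si](C)(C)C(C)(C)C | intermediate
13 | 4-[(3S,4E)-5-[2,5-bis(tert-butyldimethylsilyloxy)phenyl]-3-hydroxy-3-methylpent-4-en-1-yl]-2-(hydroxymethyl)-3,5-dimethylphenol | Cc1cc(O)c(CO)c(C)c1CC[C@](C)(O)/C=C/c1cc(O[Si](C)(C)C(C)(C)C)ccc1O[Si](C)(C)C(C)(C)C | intermediate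
14 | 3-[(3S,4E)-5-[2,5-bis(tert-butyldimethylsilyloxy)phenyl]-3-hydroxy-3-methylpent-4-en-1-yl]-6-hydroxy-2,4-dimethylbenzaldehyde | Cc1cc(O)c(C=O)c(C)c1CC[C@](C)(O)/C=C/c1cc(O[Si](C)(C)C(C)(C)C)ccc1O[Si](C)(C)C(C)(C)C | intermediate
15 | 3-[(3S,4E)-5-(2,5-dihydroxyphenyl)-3-hydroxy-3-methylpent-4-en-1-yl]-6-hydroxy-2,4-dimethylbenzaldehyde | Cc1cc(O)c(C=O)c(C)c1CC[C@](C)(O)/C=C/c1cc(O)ccc1O | target

Total step count: 7. Longest linear sequence: 6 (steps 1, 2, 4, 5, 6, 7).

Steps most likely to fail

Step 4. The benzylic electrophile may ionise prematurely and condense with electron-rich arenes (Friedel–Crafts oligomerisation). The silyloxydiene may also lose its silyl group by protonation before the C–C bond forms. The fallback makes the same bond by an anionic instead of a cationic union.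
- Setting out from 6, p-toluenesulfinic acid in aqueous formic acid should give the bench-stable 3,5-dimethyl-4-[(4-methylbenzenesulfonyl)methyl]phenol F1.
- Enone 4 is deprotonated with LiHMDS in THF at −78 °C to the lithium dienolate F2.
- F1 is then added together with one further equivalent of LiHMDS. Loss of sulfinate from the phenoxide releases the neutral 3,5-dimethyl-4-methylidenecyclohexa-2,5-dien-1-one F3.
- F3 takes up F2 by 1,6-conjugate addition, and aqueous work-up returns to the route at 11.

Step 5. Facial selectivity may be poor because the two arms of the ketone differ less than in aryl methyl ketones. Turnover may also be slow through binding of the phenoxide to titanium. The fallback replaces asymmetric catalysis by resolution.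
- Setting out from 11, MeMgCl with LaCl3·2LiCl in THF at −78 °C should give the racemic tertiary alcohol F4 by clean 1,2-addition.
- Preparative chromatography on a chiral stationary phase then separates 12 from its (R)-enantiomer F5, and the route is rejoined at 12.

Step 6. Conversion may be incomplete at the ortho carbon hindered by the neighbouring methyl group. The tertiary allylic alcohol may also ionise or transpose during prolonged heating with the magnesium salt. The fallback replaces electrophilic formylation by halogenation and metalation at low temperature.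
- Setting out from 12, NBS with catalytic i-Pr2NH in CH2Cl2 at −78 to 0 °C should brominate ring A ortho to the phenol to give the ortho-bromophenol F6. The para position is blocked and both ortho positions are equivalent.
- Excess t-BuLi in THF at −78 °C removes the two O–H protons and exchanges the bromine.
- A DMF quench then returns to the route at 14.

Further compounds
F1 | step 4 | 3,5-dimethyl-4-[(4-methylbenzenesulfonyl)methyl]phenol | Cc1ccc(cc1)S(=O)(=O)Cc1c(C)cc(O)cc1C
F2 | step 4 | lithium (E)-4-[2,5-bis(tert-butyldimethylsilyloxy)phenyl]buta-1,3-dien-2-olate | [Li+].C=C([O-])/C=C/c1cc(O[Si](C)(C)C(C)(C)C)ccc1O[Si](C)(C)C(C)(C)C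
F3 | step 4 | 3,5-dimethyl-4-methylidenecyclohexa-2,5-dien-1-one | C=C1C(C)=CC(=O)C=C1C
F4 | step 5 | racemic 4-[(4E)-5-[2,5-bis(tert-butyldimethylsilyloxy)phenyl]-3-hydroxy-3-methylpent-4-en-1-yl]-3,5-dimethylphenol | Cc1cc(O)cc(C)c1CCC(C)(O)/C=C/c1cc(O[Si](C)(C)C(C)(C)C)ccc1O[Si](C)(C)C(C)(C)C
F5 | step 5 | 4-[(3R,4E)-5-[2,5-bis(tert-butyldimethylsilyloxy)phenyl]-3-hydroxy-3-methylpent-4-en-1-yl]-3,5-dimethylphenol | Cc1cc(O)cc(C)c1CC[C@@](C)(O)/C=C/c1cc(O[Si](C)(C)C(C)(C)C)ccc1O[Si](C)(C)C(C)(C)C
F6 | step 6 | 2-bromo-4-[(3S,4E)-5-[2,5-bis(tert-butyldimethylsilyloxy)phenyl]-3-hydroxy-3-methylpent-4-en-1-yl]-3,5-dimethylphenol | Cc1cc(O)c(Br)c(C)c1CC[C@](C)(O)/C=C/c1cc(O[Si](C)(C)C(C)(C)C)ccc1O[Si](C)(C)C(C)(C)C
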